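The route rests on disconnecting ring C at C8–C14 and C9–C11 (ent-kaurane numbering). C8 lies between the C7 lactone carbonyl and the C15 ketone, so a C8=C9 double bond in the δ-lactone is a doubly activated dienophile. One ZnCl2-promoted Diels–Alder reaction with 2-acetoxy-3-(phenylthio)buta-1,3-diene closes ring C, makes C8 quaternary, sets C8 and C9 and places oxygen at C13 next to C14. The precursor is a spiro 3-propanoyl-5,6-dihydropyran-2-one whose ring A already carries the C1 enone (C2=C3), the C4 gem-dimethyl group and the C5 silyloxymethyl arm. Ring D follows by aldol closure of C16 onto C13.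

Key step: step 15

Remark: atom numbers (C1–C20) follow ent-kaurane numbering; where a SMILES has no descriptor at a centre (C8 in 23–25, C12 in 34, C16 in 36, the new carbons of 10 and 12) both epimers are meant.
Remark: ring A enters the key step as the C1 enone because, flanked by quaternary C4 and C10, it has no enolisable hydrogen (clean C8 acylation and C16 enolisation) and no dehydrogenation is then needed beside the C15/C16 ketone.

Step 1
Reactants: 1 3,3-dimethylpent-4-enoic acid; 2 (4S)-4-benzyl-1,3-oxazolidin-2-one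
Product: 4 (4S)-4-benzyl-3-(3,3-dimethylpent-4-enoyl)-1,3-oxazolidin-2-one, via mixed pivalic anhydride 3 (not isolated)
Conditions: PivCl, Et3N, THF, −20 °C; then 2, LiCl, −20 °C to rt
Reagents that add atoms: none
Why: N-acylation of the oxazolidinone by a mixed anhydride (auxiliary attachment for an Evans alkylation) is a standard acyl transfer in which the unhindered, non-pivaloyl carbonyl is attacked.

Step 2
Reactants: 4 (4S)-4-benzyl-3-(3,3-dimethylpent-4-enoyl)-1,3-oxazolidin-2-one; 5 3-bromo-2-methylprop-1-ene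
Product: 7 (4S)-4-benzyl-3-[(2S)-3,3-dimethyl-2-(2-methylprop-2-en-1-yl)pent-4-enoyl]-1,3-oxazolidin-2-one, via sodium enolate 6 (not isolated)
Conditions: NaN(SiMe3)2, THF, −78 °C; then 5, −78 to −30 °C
Reagents that add atoms: none
Why: Evans alkylation, in which the chelated (Z)-enolate is attacked by the reactive allylic bromide on the face opposite the benzyl group, should set the future C5 stereocentre (2S here).

Step 3
Reactants: 7 (4S)-4-benzyl-3-[(2S)-3,3-dimethyl-2-(2-methylprop-2-en-1-yl)pent-4-enoyl]-1,3-oxazolidin-2-one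
Product: 8 (2S)-3,3-dimethyl-2-(2-methylprop-2-en-1-yl)pent-4-en-1-ol
Conditions: LiBH4, MeOH, Et2O, 0 °C
Reagents that add atoms: none
Why: Reductive cleavage of the N-acyl oxazolidinone with borohydride is the standard auxiliary removal and should give the C6 primary alcohol without touching the alkenes or the α-stereocentre.

Step 4
Reactants: 8 (2S)-3,3-dimethyl-2-(2-methylprop-2-en-1-yl)pent-4-en-1-ol
Product: 9 tert-butyl{[(2S)-3,3-dimethyl-2-(2-methylprop-2-en-1-yl)pent-4-en-1-yl]oxy}dimethylsilane
Conditions: TBSCl, imidazole, CH2Cl2, rt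
Reagents that add atoms: tert-butyldimethylsilyl chloride (TBSCl), CC(C)(C)[Si](C)(C)Cl
Why: Imidazole-mediated silylation of the primary alcohol gives a silyl ether that should survive ozone, enolate, Lewis acid and samarium chemistry until the last step.

Step 5
Reactants: 9 tert-butyl{[(2S)-3,3-dimethyl-2-(2-methylprop-2-en-1-yl)pent-4-en-1-yl]oxy}dimethylsilane
Product: 11 (3S)-3-({[tert-butyl(dimethyl)silyl]oxy}methyl)-2,2-dimethyl-5-oxohexanal, via bis-ozonide 10 (not isolated)
Conditions: O3, CH2Cl2, −78 °C; then PPh3, −78 °C to rt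
Reagents that add atoms: ozone, [O-][O+]=O
Why: Ozonolysis with reductive work-up cleaves both terminal alkenes to the non-enolisable C3 aldehyde and the C1 methyl ketone, and C5 is α to neither carbonyl so it cannot epimerise.

Step 6
Reactants: 11 (3S)-3-({[tert-butyl(dimethyl)silyl]oxy}methyl)-2,2-dimethyl-5-oxohexanal
Product: 13 (5S)-5-({[tert-butyl(dimethyl)silyl]oxy}methyl)-4,4-dimethylcyclohex-2-en-1-one, via aldol adduct 12 (not isolated)
Conditions: piperidine, AcOH, toluene, 80 °C
Reagents that add atoms: none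
Why: Intramolecular aldol condensation (the ring-closing half of a Robinson annulation) can form a six-membered ring only by attack of the ketone methyl group (C2) on the aldehyde, and dehydration gives ring A with C2=C3.

Step 7
Reactants: 13 (5S)-5-({[tert-butyl(dimethyl)silyl]oxy}methyl)-4,4-dimethylcyclohex-2-en-1-one; 14 ethyl formate
Product: 15 (5R,6Z)-5-({[tert-butyl(dimethyl)silyl]oxy}methyl)-6-(hydroxymethylidene)-4,4-dimethylcyclohex-2-en-1-one
Conditions: NaH, EtOH (cat.), THF, 0 °C to rt; then aq. HCl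
Reagents that add atoms: none
Why: Claisen condensation with a formate is regiospecific here because C10 is the only enolisable position of the enone (C4 is quaternary), giving the chelated hydroxymethylene ketone that carries C20.

Step 8
Reactants: 15 (5R,6Z)-5-({[tert-butyl(dimethyl)silyl]oxy}methyl)-6-(hydroxymethylidene)-4,4-dimethylcyclohex-2-en-1-one; 16 2,2,2-trifluoroethyl prop-2-enoate
Product: 17 2,2,2-trifluoroethyl 3-[(1S,6R)-6-({[tert-butyl(dimethyl)silyl]oxy}methyl)-1-formyl-5,5-dimethyl-2-oxocyclohex-3-en-1-yl]propanoate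
Conditions: DBU (0.1 equiv), MeCN, 0 °C to rt
Reagents that add atoms: none
Why: Michael addition of the stabilised formyl ketone enolate to the activated acrylate builds quaternary C10, the acceptor approaching anti to the neighbouring C5 silyloxymethyl group (held pseudoaxial by allylic strain) so that C9 ends trans and C20 cis to C6.

Step 9
Reactants: 17 2,2,2-trifluoroethyl 3-[(1S,6R)-6-({[tert-butyl(dimethyl)silyl]oxy}methyl)-1-formyl-5,5-dimethyl-2-oxocyclohex-3-en-1-yl]propanoate
Product: 19 (6S,11R)-11-({[tert-butyl(dimethyl)silyl]oxy}methyl)-10,10-dimethyl-2-oxaspiro[5.5]undec-8-ene-3,7-dione, via hydroxy ester 18 (not isolated)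
Conditions: NaBH4, THF/MeOH, −78 to 0 °C
Reagents that add atoms: none
Why: Chemoselective borohydride reduction of the aldehyde (far more electrophilic at −78 °C than the hindered, conjugated C1 ketone) gives the C20 alcohol, which lactonises onto the activated trifluoroethyl ester to close the δ-lactone.

Step 10
Reactants: 19 (6S,11R)-11-({[tert-butyl(dimethyl)silyl]oxy}methyl)-10,10-dimethyl-2-oxaspiro[5.5]undec-8-ene-3,7-dione; 20 N-methoxy-N-methylpropanamide
Product: 23 (6S,11R)-11-({[tert-butyl(dimethyl)silyl]oxy}methyl)-10,10-dimethyl-4-propanoyl-2-oxaspiro[5.5]undec-8-ene-3,7-dione (C8 epimers), via lithium lactone enolate 21 (not isolated), via lithium hemiaminal adduct 22 (not isolated)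
Conditions: LiN(SiMe3)2, THF, −78 °C; then 20, −78 to 0 °C; aq. NH4Cl
Reagents that add atoms: none
Why: Crossed Claisen-type C-acylation of the lactone enolate by a Weinreb amide is clean because C8 is the only enolisable carbon in 19 and the tetrahedral adduct holds until work-up.

Step 11
Reactants: 23 (6S,11R)-11-({[tert-butyl(dimethyl)silyl]oxy}methyl)-10,10-dimethyl-4-propanoyl-2-oxaspiro[5.5]undec-8-ene-3,7-dione
Product: 26 (6S,11R)-11-({[tert-butyl(dimethyl)silyl]oxy}methyl)-10,10-dimethyl-4-propanoyl-2-oxaspiro[5.5]undeca-4,8-diene-3,7-dione, via C8 phenylselenide 24 (not isolated), via C8 selenoxide 25 (not isolated)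
Conditions: PhSeCl, pyridine, CH2Cl2, 0 °C; aq. HCl wash; then H2O2 (30% aq.), 0 °C
Reagents that add atoms: none
Why: Selenenylation of the 1,3-dicarbonyl at C8 followed by selenoxide syn-elimination, which can take a hydrogen only from C9, installs the C8=C9 bond of the doubly activated dienophile (used at once).

Step 12
Reactants: 27 benzenethiol; 28 3-chlorobutan-2-one
Product: 29 3-(phenylsulfanyl)butan-2-one
Conditions: Et3N, CH2Cl2, 0 °C to rt
Reagents that add atoms: none
Why: SN2 displacement of the activated α-chloro ketone by thiolate is fast and clean.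

Step 13
Reactants: 29 3-(phenylsulfanyl)butan-2-one
Product: 31 3-(phenylsulfanyl)but-3-en-2-one, via chloro sulfide 30 (not isolated)
Conditions: NCS, CH2Cl2, 0 °C to rt; then Et3N, rt
Reagents that add atoms: none
Why: α-Chlorination of the sulfide with NCS (through the chlorosulfonium ion) and dehydrochlorination, possible only toward the C4 methyl group, give the α-phenylthio enone.

Step 14
Reactants: 31 3-(phenylsulfanyl)but-3-en-2-one
Product: 32 3-(phenylsulfanyl)buta-1,3-dien-2-yl acetate
Conditions: isopropenyl acetate, TsOH (cat.), hydroquinone (cat.), 90 °C, acetone distilled off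
Reagents that add atoms: isopropenyl acetate, CC(=C)OC(C)=O
Why: Acid-catalysed enol acetate exchange (as used to make 2-acetoxybutadiene from methyl vinyl ketone) can give only this dienol acetate because the methyl group is the sole enolisable position.

Step 15
Reactants: 26 (6S,11R)-11-({[tert-butyl(dimethyl)silyl]oxy}methyl)-10,10-dimethyl-4-propanoyl-2-oxaspiro[5.5]undeca-4,8-diene-3,7-dione; 32 3-(phenylsulfanyl)buta-1,3-dien-2-yl acetate
Product: 33 (5R,8S,9S,10S)-cycloadduct with ring C cis-fused to the lactone (C12=C13 bearing C13 acetoxy and C12 phenylsulfanyl; C8 propanoyl; ring A C1 enone; C6 O-TBS)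
Conditions: ZnCl2 (1.5 equiv), CH2Cl2, −20 °C to rt
Reagents that add atoms: none
Why: ZnCl2 chelates the C7 lactone and C15 ketone carbonyls and lowers the LUMO of C8=C9, which then undergoes a concerted but asynchronous [4+2] cycloaddition with the electron-rich diene. The closest known reaction type is the Lewis-acid-promoted Diels–Alder reaction of 2-acyl-2-enoates with 2-acyloxy-3-arylthio-1,3-dienes, in which sulfur outweighs the acyloxy group in fixing orientation. Ring C closes as the six-membered cycloadduct ring by suprafacial formation of C9–C11 and C8–C14 in an intermolecular cycloaddition, so its fusion to the lactone is necessarily cis. C9 is set by the face of attack, which spiro C10 controls: the diene comes in on the side of the flat C1 carbonyl and away from C5 with its silyloxymethyl arm and the adjacent gem-dimethyl C4, and C8 follows from C9 because both bonds form on the same face. The regiochemistry needed (C11, the terminus next to the C–S carbon, to the β-carbon C9, so that the acetoxy carbon becomes C13) follows from the larger HOMO coefficient at that terminus, and chemoselectivity over the ring A enone from the double activation and chelation of C8=C9 against the unactivated, neopentyl C2=C3.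

Step 16
Reactants: 33 (5R,8S,9S,10S)-cycloadduct (C13 enol acetate, C12 phenylsulfanyl)
Product: 34 (5R,8S,9S,10S)-13-oxo-12-(phenylsulfanyl) compound (C12 epimers; C8 propanoyl; C6 O-TBS)
Conditions: K2CO3 (0.2 equiv), MeOH, 0 °C, short reaction time
Reagents that add atoms: none
Why: Transesterification of the enol acetate, an activated ester cleaved much faster than the hindered lactone, releases the C13 ketone, and the unselective protonation at C12 does not matter because sulfur is removed next.

Step 17
Reactants: 34 (5R,8S,9S,10S)-13-oxo-12-(phenylsulfanyl) compound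
Product: 35 (5R,8S,9S,10S)-13,15-diketone (C8 propanoyl; ring C C13 ketone; ring A enone; C6 O-TBS)
Conditions: SmI2 (2.5 equiv), THF/MeOH, −78 °C
Reagents that add atoms: none
Why: Reductive cleavage of the C–S bond α to the ketone by SmI2 (two single-electron transfers, the samarium enolate being protonated by methanol) is far faster at −78 °C than reduction of the other ketone, the enone or the lactone.

Step 18
Reactants: 35 (5R,8S,9S,10S)-13,15-diketone
Product: 36 (5R,8S,9S,10S,13S)-13-hydroxy-15-oxo ring D ketol (C16 methyl of either configuration; C6 O-TBS)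
Conditions: TiCl4 (2.2 equiv), i-Pr2NEt (1.2 equiv), CH2Cl2, −78 to −40 °C
Reagents that add atoms: none
Why: Intramolecular titanium-enolate aldol addition (soft enolisation), in which TiCl4 chelates the C7/C15 1,3-dicarbonyl so that the amine removes a C16 hydrogen selectively and the enolate adds to the C13 ketone from the face on which the axial C15 sits, fixes C13 because the bicyclo[3.2.1]octane can close only one way.

Step 19
Reactants: 36 (5R,8S,9S,10S,13S)-13-hydroxy-15-oxo ring D ketol (C16 epimers)
Product: 38 (5R,8S,9S,10S,13S,16R)-ketol (6-O-TBS ether of the target), via dilithium alkoxide enolate 37 (not isolated)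
Conditions: LiN(SiMe3)2 (3 equiv), THF, −78 to −40 °C; then AcOH, −78 °C
Reagents that add atoms: none
Why: Enolisation and kinetic protonation: C16–H is the only enolisable hydrogen left, and protonation of the C15=C16 enolate from the less hindered exo face (the side of the one-carbon bridge C14) should put hydrogen exo and the methyl group endo, which is 16R, whichever epimer enters.

Step 20
Reactants: 38 (5R,8S,9S,10S,13S,16R)-ketol TBS ether
Product: 39 CNP0533761.1, (5R,8S,9S,10S,13S,16R)
Conditions: HF·pyridine, pyridine, THF, 0 °C to rt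
Reagents that add atoms: none
Why: Buffered fluoride cleavage of the primary silyl ether frees C6–OH without enolising C16 or opening the β-ketol.

Compound list
1 | 3,3-dimethylpent-4-enoic acid | C=CC(C)(C)CC(=O)O | starting material
2 | (4S)-4-benzyl-1,3-oxazolidin-2-one | O=C1OC[C@H](Cc2ccccc2)N1 | starting material
3 | 3,3-dimethylpent-4-enoic pivalic anhydride | C=CC(C)(C)CC(=O)OC(=O)C(C)(C)C | intermediate
4 | (4S)-4-benzyl-3-(3,3-dimethylpent-4-enoyl)-1,3-oxazolidin-2-one | C=CC(C)(C)CC(=O)N1C(=O)OC[C@@H]1Cc1ccccc1 | intermediate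
5 | 3-bromo-2-methylprop-1-ene | C=C(C)CBr | starting material
6 | sodium (Z)-enolate of 4 | C=CC(C)(C)/C=C(\[O-])N1C(=O)OC[C@@H]1Cc1ccccc1.[Na+] | intermediate
7 | (4S)-4-benzyl-3-[(2S)-3,3-dimethyl-2-(2-methylprop-2-en-1-yl)pent-4-enoyl]-1,3-oxazolidin-2-one | C=CC(C)(C)[C@H](CC(C)=C)C(=O)N1C(=O)OC[C@@H]1Cc1ccccc1 | intermediate
8 | (2S)-3,3-dimethyl-2-(2-methylprop-2-en-1-yl)pent-4-en-1-ol | C=CC(C)(C)[C@H](CC(C)=C)CO | intermediate
9 | TBS ether of 8 | C=CC(C)(C)[C@H](CC(C)=C)CO[Si](C)(C)C(C)(C)C | intermediate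
10 | bis(1,2,4-trioxolane) of 9 (ozonide carbons unassigned) | C1(OOCO1)C(C)(C)[C@H](CC2(C)OOCO2)CO[Si](C)(C)C(C)(C)C | intermediate
11 | (3S)-3-({[tert-butyl(dimethyl)silyl]oxy}methyl)-2,2-dimethyl-5-oxohexanal | O=CC(C)(C)[C@H](CC(C)=O)CO[Si](C)(C)C(C)(C)C | intermediate
12 | (5S)-5-(TBS-oxymethyl)-3-hydroxy-4,4-dimethylcyclohexan-1-one (C3 epimers) | O=C1CC(O)C(C)(C)[C@@H](CO[Si](C)(C)C(C)(C)C)C1 | intermediate
13 | (5S)-5-({[tert-butyl(dimethyl)silyl]oxy}methyl)-4,4-dimethylcyclohex-2-en-1-one | O=C1C=CC(C)(C)[C@@H](CO[Si](C)(C)C(C)(C)C)C1 | intermediate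
14 | ethyl formate | CCOC=O | starting material
15 | (5R,6Z)-5-(TBS-oxymethyl)-6-(hydroxymethylidene)-4,4-dimethylcyclohex-2-en-1-one | O/C=C1\C(=O)C=CC(C)(C)[C@H]1CO[Si](C)(C)C(C)(C)C | intermediate
16 | 2,2,2-trifluoroethyl prop-2-enoate | C=CC(=O)OCC(F)(F)F | starting material
17 | 2,2,2-trifluoroethyl 3-[(1S,6R)-6-(TBS-oxymethyl)-1-formyl-5,5-dimethyl-2-oxocyclohex-3-en-1-yl]propanoate | O=C[C@@]1(CCC(=O)OCC(F)(F)F)C(=O)C=CC(C)(C)[C@H]1CO[Si](C)(C)C(C)(C)C | intermediate
18 | 2,2,2-trifluoroethyl 3-[(1S,6R)-6-(TBS-oxymethyl)-1-(hydroxymethyl)-5,5-dimethyl-2-oxocyclohex-3-en-1-yl]propanoate | OC[C@@]1(CCC(=O)OCC(F)(F)F)C(=O)C=CC(C)(C)[C@H]1CO[Si](C)(C)C(C)(C)C | intermediate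
19 | (6S,11R)-11-(TBS-oxymethyl)-10,10-dimethyl-2-oxaspiro[5.5]undec-8-ene-3,7-dione (spirolactone, ring A enone) | O=C1CC[C@]2(CO1)C(=O)C=CC(C)(C)[C@H]2CO[Si](C)(C)C(C)(C)C | intermediate
20 | N-methoxy-N-methylpropanamide | CCC(=O)N(C)OC | starting material
21 | lithium enolate of lactone 19 (C7–O–Li, C7=C8) | [Li]OC1=CC[C@]2(CO1)C(=O)C=CC(C)(C)[C@H]2CO[Si](C)(C)C(C)(C)C | intermediate
22 | lithium hemiaminal adduct of 21 and 20 | CCC(O[Li])(N(C)OC)C1C[C@]2(COC1=O)C(=O)C=CC(C)(C)[C@H]2CO[Si](C)(C)C(C)(C)C | intermediate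
23 | (6S,11R)-11-(TBS-oxymethyl)-10,10-dimethyl-4-propanoyl-2-oxaspiro[5.5]undec-8-ene-3,7-dione (C8 epimers) | CCC(=O)C1C[C@]2(COC1=O)C(=O)C=CC(C)(C)[C@H]2CO[Si](C)(C)C(C)(C)C | intermediate
24 | C8 phenylselanyl derivative of 23 | CCC(=O)C1([Se]c3ccccc3)C[C@]2(COC1=O)C(=O)C=CC(C)(C)[C@H]2CO[Si](C)(C)C(C)(C)C | intermediate
25 | C8 selenoxide of 24 | CCC(=O)C1([Se](=O)c3ccccc3)C[C@]2(COC1=O)C(=O)C=CC(C)(C)[C@H]2CO[Si](C)(C)C(C)(C)C | intermediate
26 | (6S,11R)-11-(TBS-oxymethyl)-10,10-dimethyl-4-propanoyl-2-oxaspiro[5.5]undeca-4,8-diene-3,7-dione (dienophile, C8=C9) | CCC(=O)C1=C[C@]2(COC1=O)C(=O)C=CC(C)(C)[C@H]2CO[Si](C)(C)C(C)(C)C | intermediate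
27 | benzenethiol | Sc1ccccc1 | starting material
28 | 3-chlorobutan-2-one | CC(Cl)C(C)=O | starting material
29 | 3-(phenylsulfanyl)butan-2-one | CC(Sc1ccccc1)C(C)=O | intermediate
30 | 3-chloro-3-(phenylsulfanyl)butan-2-one | CC(Cl)(Sc1ccccc1)C(C)=O | intermediate
31 | 3-(phenylsulfanyl)but-3-en-2-one | C=C(Sc1ccccc1)C(C)=O | intermediate
32 | 3-(phenylsulfanyl)buta-1,3-dien-2-yl acetate | C=C(OC(C)=O)C(=C)Sc1ccccc1 | intermediate
33 | (5R,8S,9S,10S)-Diels–Alder adduct: C13 enol acetate, C12 phenylsulfanyl, C8 propanoyl, ring A enone, C6 O-TBS | CCC(=O)[C@]23CC(OC(C)=O)=C(Sc4ccccc4)C[C@H]2[C@]1(COC3=O)C(=O)C=CC(C)(C)[C@H]1CO[Si](C)(C)C(C)(C)C | intermediate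
34 | (5R,8S,9S,10S)-13-oxo-12-(phenylsulfanyl) compound (C12 epimers) | CCC(=O)[C@]23CC(=O)C(Sc4ccccc4)C[C@H]2[C@]1(COC3=O)C(=O)C=CC(C)(C)[C@H]1CO[Si](C)(C)C(C)(C)C | intermediate
35 | (5R,8S,9S,10S)-13,15-diketone | CCC(=O)[C@]23CC(=O)CC[C@H]2[C@]1(COC3=O)C(=O)C=CC(C)(C)[C@H]1CO[Si](C)(C)C(C)(C)C | intermediate
36 | (5R,8S,9S,10S,13S)-13-hydroxy-15-oxo ketol, C16 epimers, C6 O-TBS | CC1C(=O)[C@]23C[C@@]1(O)CC[C@H]2[C@]1(COC3=O)C(=O)C=CC(C)(C)[C@H]1CO[Si](C)(C)C(C)(C)C | intermediate
37 | dilithium C13 alkoxide C15=C16 enolate of 36 | CC1=C(O[Li])[C@]23C[C@@]1(O[Li])CC[C@H]2[C@]1(COC3=O)C(=O)C=CC(C)(C)[C@H]1CO[Si](C)(C)C(C)(C)C | intermediate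
38 | (5R,8S,9S,10S,13S,16R)-ketol, 6-O-TBS ether of the target | C[C@H]1C(=O)[C@]23C[C@@]1(O)CC[C@H]2[C@]1(COC3=O)C(=O)C=CC(C)(C)[C@H]1CO[Si](C)(C)C(C)(C)C | intermediate
39 | CNP0533761.1, (5R,8S,9S,10S,13S,16R) | C[C@H]1C(=O)[C@]23C[C@@]1(O)CC[C@H]2[C@]1(COC3=O)C(=O)C=CC(C)(C)[C@H]1CO | target

Total step count: 20. Longest linear sequence: 17 steps (steps 1–11 and 15–20); the diene branch is 3 steps (12–14).

Steps most likely to fail

1. Step 15. What may go wrong: the diene may add to the C5 face of C8=C9, may react through the O=C15–C8=C9 oxadiene in an inverse-demand hetero-cycloaddition, or may decompose under the Lewis acid before the hindered C9 is reached. The fallback sets out from 26 and comes back at 35, building ring C stepwise. Copper-catalysed conjugate addition of (3-methylbut-3-en-1-yl)magnesium bromide (CuBr·SMe2 cat., Me3SiCl, THF, −78 °C) to C9 of 26, again anti to C5, should give the C9 3-methylbut-3-enyl β-keto lactone F1. Oxidative radical cyclisation with Mn(OAc)3 and Cu(OAc)2 in AcOH should then give the ring C 13-methylidene compound F2: the C8 radical attacks the terminal alkene carbon, which becomes C14, and the tertiary C13 radical is oxidised to the exocyclic alkene. Here the cis ring fusion is set in the closure, the C9 chain reaching C8 on its own face. Ozonolysis of the electron-rich exocyclic alkene (O3, CH2Cl2/MeOH, −78 °C; Me2S), which reacts well before the ring A enone, gives 35.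

2. Step 18. What may go wrong: the C16 enolate may close slowly because its C=C bond lies inside the five-membered ring being formed, which allows enolisation at C12 or C14 of the C13 ketone to compete, or the aldol equilibrium may not favour the bridged ketol. The fallback sets out from 33 and comes back at 36; it fixes the enol ether before the C13 ketone exists. Soft enolisation of the C15 ketone, the only enolisable ketone in 33 (t-BuMe2SiOTf, Et3N, CH2Cl2, −78 to 0 °C), should give the (Z)-C15 silyl enol ether F3. Brief methanolysis of the enol acetate (K2CO3, MeOH, 0 °C) gives the C13 ketone silyl enol ether F4, and SmI2 (THF/MeOH, −78 °C) removes sulfur to give the desulfurised silyl enol ether F5. BF3·OEt2 (CH2Cl2, −78 °C) then promotes an intramolecular Mukaiyama aldol addition of the regiodefined enol ether to C13, an irreversible closure that gives 36 after aqueous work-up.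

3. Step 19. What may go wrong: protonation of the enolate on the endo face, or equilibration during quench and work-up, would leave the 16S epimer. The fallback sets out from 36 and comes back at 38; it replaces proton delivery by hydrogen delivery to an alkene. LiN(SiMe3)2 (2.2 equiv) followed by PhSeCl (THF, −78 °C) should give the C16 phenylselenide F6. Oxidation with H2O2 and syn-elimination, possible only toward the C17 methyl group, gives the 16-methylidene-15-ketone F7. Hydrogenation with RhCl(PPh3)3 (H2, benzene, rt) should reduce only the unhindered exocyclic alkene and add hydrogen from the exo face (C14 side), giving 38.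

Further compounds
F1 | step 15 | (5R,9R,10S)-C9 3-methylbut-3-enyl β-keto lactone (C8 epimers), C6 O-TBS | CCC(=O)C1[C@@H](CCC(C)=C)[C@]2(COC1=O)C(=O)C=CC(C)(C)[C@H]2CO[Si](C)(C)C(C)(C)C
F2 | step 15 | (5R,8S,9S,10S)-ring C 13-methylidene compound (C8 propanoyl), C6 O-TBS | CCC(=O)[C@]23CC(=C)CC[C@H]2[C@]1(COC3=O)C(=O)C=CC(C)(C)[C@H]1CO[Si](C)(C)C(C)(C)C
F3 | step 18 | (Z)-C15 tert-butyldimethylsilyl enol ether of 33 | C/C=C(\O[Si](C)(C)C(C)(C)C)[C@]23CC(OC(C)=O)=C(Sc4ccccc4)C[C@H]2[C@]1(COC3=O)C(=O)C=CC(C)(C)[C@H]1CO[Si](C)(C)C(C)(C)C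
F4 | step 18 | (Z)-C15 silyl enol ether with C13 ketone and C12 phenylsulfanyl (C12 epimers) | C/C=C(\O[Si](C)(C)C(C)(C)C)[C@]23CC(=O)C(Sc4ccccc4)C[C@H]2[C@]1(COC3=O)C(=O)C=CC(C)(C)[C@H]1CO[Si](C)(C)C(C)(C)C
F5 | step 18 | (Z)-C15 silyl enol ether with C13 ketone, desulfurised | C/C=C(\O[Si](C)(C)C(C)(C)C)[C@]23CC(=O)CC[C@H]2[C@]1(COC3=O)C(=O)C=CC(C)(C)[C@H]1CO[Si](C)(C)C(C)(C)C
F6 | step 19 | C16 phenylselanyl derivative of 36 (C16 epimers) | CC1([Se]c4ccccc4)C(=O)[C@]23C[C@@]1(O)CC[C@H]2[C@]1(COC3=O)C(=O)C=CC(C)(C)[C@H]1CO[Si](C)(C)C(C)(C)C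
F7 | step 19 | (5R,8S,9S,10S,13S)-16-methylidene-15-ketone, C6 O-TBS | C=C1C(=O)[C@]23C[C@@]1(O)CC[C@H]2[C@]1(COC3=O)C(=O)C=CC(C)(C)[C@H]1CO[Si](C)(C)C(C)(C)C
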